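## Analysis of the target

Agrimol B (35) is a linear trimer of acylphloroglucinol units: two identical outer rings A and a central ring B, joined by two CH2 bridges, with every ring carbon substituted. Numbering used throughout: ring A carries butanoyl at C1, OH at C2, the bridge at C3, OH at C4, CH3 at C5 and OCH3 at C6; ring B carries the bridges at C1 and C3, OH at C2, C4 and C6, and the (S)-2-methylbutanoyl group at C5. The only stereocentre is the α-carbon of the ring B ketone. Nothing else in the molecule can control it, so it has to come from the chiral pool, and because it is enolisable it should arrive late and meet neither base nor warm Lewis acid. The free polyphenol is delicate: the electron-rich diarylmethane bridges cleave and scramble by retro-Friedel–Crafts reaction in acid or base, the phenols are air-sensitive, and the aryl ketones are photoactive. The difficulty is twofold: the bridges must join defined carbons without the over-alkylation statistics of methylene coupling, and three rings of nearly equal nucleophilicity must take up two different acyl groups at fixed positions. The plan rests on ring B, whose carbons alternate between oxygen-bearing (C2, C4, C6) and carbon-bearing (C1, C3, C5). C3–C4 can therefore be the two carbons of an alkynyl ether carrying one CH2–ring A arm, and C2–C1–C6–C5 the four carbons of a 3-alkoxycyclobutenone carrying the other.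

## Retrosynthetic reasoning

35 from 34. The last operation only removes four benzyl ethers by hydrogenolysis. Benzyl is chosen because it survives base, organolithium reagents, long-wavelength light and cold dilute acid, and because it leaves under neutral conditions that neither scramble the bridges nor touch the stereocentre.

34 from 31 and 33. The ring B C5–C(=O) bond is cut last, so the stereocentre afterwards sees only hydrogenolysis. Triol 31 has exactly one aromatic C–H (ring B C5), so the acylation has no regiochemical choice. Acid chloride 33 comes from the chiral-pool acid 32 without base.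

31 from 30. Ring B carries tert-butyl ethers and rings A carry benzyl ethers. Cold acid therefore frees ring B alone and turns it into the most nucleophilic ring just before it is acylated.

30 from 28. The two ring A C1–C(=O) bonds are cut next. A Friedel–Crafts reaction could not tell ring A C1–H from ring B C5–H, so ring A C1 carries a bromine from the start and the butanoyl groups enter by bromine–lithium exchange and an external butanoyl donor. The bromine also blocks the one ring position through which the benzylic bromide 8 could condense with itself.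

28 from 23 and 15 (key disconnection). Ring B is cut at C2–C3 and C4–C5; the C1–C2 bond of the cyclobutenone is broken and re-formed in the cascade. Cutting here means both diarylmethane bonds already exist on an sp3 carbon of 23 and on the propargylic carbon of 15. Neither bridge is then made by aromatic substitution, the 2:1 stoichiometry of ring A to ring B is built in, and the three oxygens arrive in the 1,3,5 relationship. The forward reaction has to open 23 to a vinylketene without heat, add it to 15 with the correct orientation, and close the six-membered ring.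

15 from 8 and 13, and 13 from 9. The propargylic C–C bond is cut to the lithium acetylide of 13 and benzylic bromide 8. Alkyne 13 comes from vinyl ether 9 by bromination and two eliminations.

23 from 21 and 13, and 21 from 8 and 16. The four-membered ring is cut into ketene 22 (from acid chloride 21) and the same alkyne 13. The three-carbon acid 20 behind 21 comes from bromide 8 by malonate homologation with 16. Both partners of the key step therefore branch from one intermediate, 8.

8 from 1. The ring A pattern is drawn from the symmetric triol 1, which already holds the C-methyl group. Formylation meets two equivalent positions, O-methylation picks the hydroxyl para to the formyl group, bromination takes the only carbon left, and benzylation, reduction and bromide formation complete 8. No step depends on a choice between similar ring positions.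

## Alternatives that were turned down

Alternative 1: The two ring A C1–C(=O) bonds are made last on the finished three-ring skeleton. A substrate with all seven phenolic oxygens butanoylated and both ring A C1 positions brominated is treated with an alkyllithium at very low temperature. Each aryllithium takes the butanoyl group from the neighbouring C2 ester (anionic ortho-Fries shift) and gives A1, the trimer with both ring A ketones, free C2 hydroxyls and five remaining esters.
- For: the acyl group is delivered intramolecularly and regiospecifically without Lewis acid, and the esters serve as protecting group and acyl source at once.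
- Against: the step does not address the assembly of the two bridges, which would still fall to electrophilic methylene coupling. The exchange has to outrun attack on seven ester carbonyls and removal of their acidic α-hydrogens. A1 still lacks the ring B acyl group while ring B carries three butanoates, so a Lewis acid used for the last acylation can move butanoyl, the wrong group, onto ring B C5. That forces a prior saponification to a scrambling-prone polyphenol.
- Comparison: alternative 1 is stronger on economy of acyl delivery and needs no photochemistry, and the chosen route borrows its bromine placeholder at ring A C1. In exchange the chosen route offers a defined construction of the skeleton and an exchange substrate that contains only ethers.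

Alternative 2: Both outer rings are cut at C5–C6 and C1–C2. A ring B core with two 1-methoxy-1,3-bis(silyloxy)diene arms adds twice to the alkynone 1-methoxyhex-1-yn-3-one A3. Loss of methanol and of the silyl groups aromatises both rings to A2, with rings A complete and ring B a tribenzyl ether free at C5.
- For: two hexasubstituted rings form in one two-directional operation, the butanoyl groups come with the dienophile, and the orientation follows from the polarity match of the nucleophilic diene terminus with the β-carbon of the ynone.
- Against: the diene carbons are fully substituted and A3 is deactivated by its donor group, so the addition is likely to be a stepwise Michael–aldol sequence that must form four bonds at congested carbons. The bis(β-keto ester) precursor needs a ring B bis(benzylic halide) that has a free nucleophilic ring position and can condense with itself. Four silyl enol ethers must survive. A2 leaves ring B C5 to be acylated beside four free ring A phenols.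
- Comparison: alternative 2 is stronger in that ring A arrives acylated and no organolithium or light is needed. The chosen route builds one ring instead of two, from two partners that derive from one benzylic bromide, with the orientation fixed by a single polar [2+2] event.

Alternative 3: Ring B is cut at C1–C6 and C3–C4. A 3-oxoglutarate diester that already bears both arylmethyl arms is converted to its magnesium enolates and C-acylated at both α-carbons by malonyl dichloride A5. This gives the cyclohexanetrione diester A4 as a diastereomer mixture; hydrogenolysis, decarboxylation and enolisation would then give the ring B triol.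
- For: cheap polyketide-like logic, no photochemistry, rings A fully acylated beforehand, the 1,3 placing of the arms guaranteed, and ring B emerging unprotected.
- Against: both acylations create quaternary carbons at already trisubstituted enolate carbons. After the first C-acylation the ring can close through oxygen as easily as through carbon and give a hydroxypyranone, six-membered either way. A5 forms ketenes with amine bases. The non-enolisable trione A4 is open to retro-Claisen cleavage during decarboxylation.
- Comparison: alternative 3 is stronger on cost and on step count for ring B. Nothing in the substrate decides C- against O-acylation, whereas in the benzannulation the order of bond formation is fixed by alkyne polarisation and by orbital-symmetry-allowed ring opening and closure.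

Key step: step 14

Assumption: 2,4,6-trihydroxytoluene (1) is taken as purchasable and replaces a resorcinol-type start such as 5-methoxyresorcinol, whose two successive C-functionalisations would not be regioselective.

Abbreviations: Ar1 = 2,6-bis(benzyloxy)-3-bromo-4-methoxy-5-methylphenyl (bromine on ring A C1); Ar2 = 2,6-bis(benzyloxy)-3-butanoyl-4-methoxy-5-methylphenyl.

## Route

Step 1
Reactants: 1 2,4,6-trihydroxytoluene
Product: 3 2,4,6-trihydroxy-3-methylbenzaldehyde, via iminium salt 2 (not isolated)
Conditions: POCl3, DMF, EtOAc, 0 °C → rt; then H2O, 50 °C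
Reagents that add atoms: N,N-dimethylformamide, CN(C)C=O; water, O
Why: Vilsmeier–Haack formylation of a phloroglucinol; the two free ring carbons of 1 are equivalent, so only one aldehyde can form, and the iminium group of 2 deactivates the ring against a second attack.

Step 2
Reactants: 3 2,4,6-trihydroxy-3-methylbenzaldehyde
Product: 4 2,6-dihydroxy-4-methoxy-3-methylbenzaldehyde
Conditions: Me2SO4 (1.0 equiv), K2CO3 (1.0 equiv), acetone, 0 °C → rt
Reagents that add atoms: dimethyl sulfate, COS(=O)(=O)OC
Why: Williamson O-methylation; the hydroxyl para to the formyl group is the most acidic and the only one not held in a hydrogen-bond chelate with the carbonyl, so one equivalent of base and electrophile should methylate it selectively and place the methoxy group beside the C-methyl group.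

Step 3
Reactants: 4 2,6-dihydroxy-4-methoxy-3-methylbenzaldehyde
Product: 5 3-bromo-2,6-dihydroxy-4-methoxy-5-methylbenzaldehyde
Conditions: NBS (1.0 equiv), MeCN, 0 °C
Reagents that add atoms: N-bromosuccinimide, O=C1CCC(=O)N1Br
Why: Electrophilic aromatic bromination at the single remaining ring carbon, which is activated by three oxygens; the bromine marks ring A C1 for the later butanoyl group and removes the ring position through which the benzylic bromide 8 could alkylate itself.

Step 4
Reactants: 5 3-bromo-2,6-dihydroxy-4-methoxy-5-methylbenzaldehyde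
Product: 6 2,6-bis(benzyloxy)-3-bromo-4-methoxy-5-methylbenzaldehyde
Conditions: BnBr (2.5 equiv), K2CO3, DMF, 60 °C
Reagents that add atoms: benzyl bromide, BrCc1ccccc1
Why: Williamson etherification; both phenols are chelated and flanked, hence the polar solvent and warming, and no other nucleophilic site remains.

Step 5
Reactants: 6 2,6-bis(benzyloxy)-3-bromo-4-methoxy-5-methylbenzaldehyde
Product: 7 (Ar1)methanol
Conditions: NaBH4, THF–MeOH, 0 °C
Reagents that add atoms: none
Why: Hydride reduction of the aldehyde; aryl bromide and ethers are inert to NaBH4.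

Step 6
Reactants: 7 (Ar1)methanol
Product: 8 1,3-bis(benzyloxy)-4-bromo-2-(bromomethyl)-5-methoxy-6-methylbenzene (Ar1–CH2Br)
Conditions: PBr3, Et2O, −10 °C; crude product used at once
Reagents that add atoms: phosphorus tribromide, BrP(Br)Br
Why: Conversion of a benzylic alcohol into the bromide; the bromide is electron-rich and ionises easily, but with every ring position occupied it cannot undergo Friedel–Crafts self-condensation and should be usable without purification.

Step 7
Reactants: 9 tert-butyl vinyl ether
Product: 11 (Z)-1-bromo-2-tert-butoxyethene, via dibromo ether 10 (not isolated)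
Conditions: Br2, pentane, −78 °C; then Et3N, −78 → 40 °C
Reagents that add atoms: bromine, BrBr
Why: Bromine addition to the enol ether and amine-induced anti-dehydrobromination of the α,β-dibromo ether; the Z isomer is expected to predominate, and either isomer leads to 13 in step 8.

Step 8
Reactants: 11 (Z)-1-bromo-2-tert-butoxyethene
Product: 13 tert-butoxyacetylene, via sodium acetylide 12 (not isolated)
Conditions: NaNH2 (2.2 equiv), NH3(l), −33 °C; then NH4Cl, pentane extraction; stored at −20 °C
Reagents that add atoms: none
Why: Base-induced elimination of HBr from a 2-bromovinyl ether gives the alkynyl ether, which is held as its acetylide until the quench; 13 is kept cold because tert-butyl alkynyl ethers lose isobutene on warming.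

Step 9
Reactants: 13 tert-butoxyacetylene; 8 Ar1–CH2Br
Product: 15 1,3-bis(benzyloxy)-4-bromo-2-(3-tert-butoxyprop-2-yn-1-yl)-5-methoxy-6-methylbenzene, via lithium acetylide 14 (not isolated)
Conditions: n-BuLi (1.0 equiv relative to 13), THF, −78 °C; then 8, DMPU, −78 → 0 °C
Reagents that add atoms: none
Why: Alkylation of a lithium alkoxyacetylide with a reactive benzylic bromide; all n-BuLi is consumed before 8 is added, so the aryl bromide is not exchanged, and the acetylide is too weak a base to isomerise the product to an allenyl ether.

Step 10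
Reactants: 16 diethyl malonate; 8 Ar1–CH2Br
Product: 18 diethyl 2-(Ar1-methyl)propanedioate, via sodium malonate 17 (not isolated)
Conditions: NaH, THF–DMF, 0 °C (16 in excess); then 8, rt
Reagents that add atoms: none
Why: Malonic ester alkylation; the excess of enolate suppresses dialkylation.

Step 11
Reactants: 18 diethyl 2-(Ar1-methyl)propanedioate
Product: 20 3-(Ar1)propanoic acid, via malonic acid 19 (not isolated)
Conditions: KOH, EtOH–H2O, reflux; HCl to pH 2; then pyridine, 110 °C
Reagents that add atoms: potassium hydroxide, [K+].[OH-]
Why: Saponification followed by thermal decarboxylation of the malonic acid; benzyl ethers and the aryl bromide tolerate both stages.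

Step 12
Reactants: 20 3-(Ar1)propanoic acid
Product: 21 3-(Ar1)propanoyl chloride
Conditions: (COCl)2, DMF (cat.), CH2Cl2, 0 °C → rt
Reagents that add atoms: oxalyl chloride, ClC(=O)C(=O)Cl
Why: Standard acid chloride formation through the chloroiminium catalyst; only volatile by-products.

Step 13
Reactants: 21 3-(Ar1)propanoyl chloride; 13 tert-butoxyacetylene
Product: 23 4-(Ar1-methyl)-3-tert-butoxycyclobut-2-en-1-one (racemic), via ketene 22 (not isolated)
Conditions: Et3N (1.3 equiv), 13 (3 equiv), Et2O, 0 °C → rt, 21 added slowly
Reagents that add atoms: none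
Why: Dehydrochlorination gives the monoalkylketene 22, which undergoes [2+2] cycloaddition with the ynol ether; the nucleophilic terminal carbon of 13 attacks the ketene carbonyl carbon, so the alkoxy group ends at C3 and the arylmethyl group at C4. Slow addition into excess 13 keeps the ketene concentration low against dimerisation, and the C4 stereocentre is formed racemic and disappears in step 14.

Step 14
Reactants: 23 4-(Ar1-methyl)-3-tert-butoxycyclobut-2-en-1-one; 15 1,3-bis(benzyloxy)-4-bromo-2-(3-tert-butoxyprop-2-yn-1-yl)-5-methoxy-6-methylbenzene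
Product: 28 2,6-bis(Ar1-methyl)-3,5-di-tert-butoxyphenol, via vinylketene 24 (not isolated), via vinylcyclobutenone 25 (not isolated), via dienylketene 26 (not isolated), via cyclohexadienone 27 (not isolated)
Conditions: hν (λ > 300 nm, Pyrex filter), 15 (1.2 equiv), degassed toluene, 20 °C; then 70 °C in the dark
Reagents that add atoms: none
Why: Excitation of the enone chromophore of 23 opens the four-membered ring to vinylketene 24 at room temperature, below the temperature at which the tert-butyl alkynyl ether 15 fragments. The ketene carbonyl carbon of 24 is attacked by the nucleophilic β-carbon of 15, the carbon that bears the arylmethyl arm and is polarised by the alkoxy group, so the [2+2] cycloaddition gives 25 with the new ring B bonds C2–C3 and C4–C5 and with oxygen and carbon substituents alternating. 25 then undergoes 4π electrocyclic opening to the (Z)-dienylketene 26, which closes ring B by a thermally allowed disrotatory 6π electrocyclisation (bond C1–C2) to cyclohexadienone 27, and enolisation gives phenol 28. The closest known reaction type is the Danheiser benzannulation of cyclobutenones with alkoxy- and silyloxyalkynes, used here in its photochemical mode. No stereocentre is kept, since the sp3 carbons of 23, 25 and 27 all become aromatic. The step needs regioselectivity in the [2+2] event, which the donor polarisation of the ynol ether secures, and chemoselectivity for 15 over ketene dimerisation or O-acylation of the product, which the excess of the electron-rich alkyne and the two arylmethyl groups flanking the phenol of 28 should secure. Light above 300 nm is absorbed by the enone but hardly by the bromoarenes, so the aryl bromides should survive, and the gentle warming at the end drives remaining 25 on to 28 once 15 has been consumed.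

Step 15
Reactants: 28 2,6-bis(Ar1-methyl)-3,5-di-tert-butoxyphenol
Product: 30 2,6-bis(Ar2-methyl)-3,5-di-tert-butoxyphenol, via trilithio species 29 (not isolated)
Conditions: t-BuLi (5.2 equiv), THF, −78 °C; then N-methoxy-N-methylbutanamide (3 equiv), −78 → 0 °C; aq NH4Cl
Reagents that add atoms: N-methoxy-N-methylbutanamide, CCCC(=O)N(C)OC
Why: Deprotonation of the phenol and double bromine–lithium exchange, then Weinreb ketone synthesis; exchange at −78 °C is faster than removal of benzylic ether or bridge hydrogens, the chelated tetrahedral adduct prevents over-addition, and ring B C5–H is not touched, so butanoyl enters ring A C1 only.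

Step 16
Reactants: 30 2,6-bis(Ar2-methyl)-3,5-di-tert-butoxyphenol
Product: 31 2,4-bis(Ar2-methyl)benzene-1,3,5-triol
Conditions: CF3CO2H, Et3SiH, CH2Cl2, 0 °C
Reagents that add atoms: none
Why: Acidolysis of the aryl tert-butyl ethers, which cleave far faster than aryl benzyl ethers in cold dilute acid; the silane reduces the tert-butyl cation before it can alkylate ring B C5, and the twisted, doubly ortho-substituted ring A ketones should resist ionic hydrogenation under these conditions.

Step 17
Reactants: 32 (S)-2-methylbutanoic acid
Product: 33 (S)-2-methylbutanoyl chloride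
Conditions: (COCl)2, DMF (cat.), CH2Cl2, 0 °C → rt; used crude
Reagents that add atoms: oxalyl chloride, ClC(=O)C(=O)Cl
Why: Acid chloride formation without amine base, so no ketene is formed and the α-stereocentre keeps its (S) configuration.

Step 18
Reactants: 31 2,4-bis(Ar2-methyl)benzene-1,3,5-triol; 33 (S)-2-methylbutanoyl chloride
Product: 34 (2S)-1-[3,5-bis(Ar2-methyl)-2,4,6-trihydroxyphenyl]-2-methylbutan-1-one
Conditions: TiCl4 (4 equiv), CH2Cl2, −78 → −20 °C; cold dilute HCl work-up
Reagents that add atoms: none
Why: Friedel–Crafts C-acylation of a free, doubly alkylated phloroglucinol through its titanium phenoxide; ring B C5 is the only aromatic C–H in 31, so no regiochemical choice exists, and the very nucleophilic ring should react at temperatures where TiCl4 does not yet cleave benzyl ethers. The stereocentre is carried in from 33 and should stay (S) because no base is present and the chelated ketone is kept cold.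

Step 19
Reactants: 34 (2S)-1-[3,5-bis(Ar2-methyl)-2,4,6-trihydroxyphenyl]-2-methylbutan-1-one
Product: 35 agrimol B
Conditions: H2 (1 atm), 10% Pd/C, EtOAc, rt
Reagents that add atoms: none
Why: Hydrogenolysis of four aryl benzyl ethers under neutral conditions; hydrogen-bonded, doubly ortho-substituted aryl ketones and diarylmethane C–C bonds are not reduced at 1 atm, and the stereocentre is not exposed to acid or base.

## Compound list

1 | 2,4,6-trihydroxytoluene | Cc1c(O)cc(O)cc1O | starting material
2 | N-[(2,4,6-trihydroxy-3-methylphenyl)methylidene]-N-methylmethanaminium chloride | C[N+](C)=Cc1c(O)c(C)c(O)cc1O.[Cl-] | intermediate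
3 | 2,4,6-trihydroxy-3-methylbenzaldehyde | O=Cc1c(O)c(C)c(O)cc1O | intermediate
4 | 2,6-dihydroxy-4-methoxy-3-methylbenzaldehyde | O=Cc1c(O)c(C)c(OC)cc1O | intermediate
5 | 3-bromo-2,6-dihydroxy-4-methoxy-5-methylbenzaldehyde | O=Cc1c(O)c(C)c(OC)c(Br)c1O | intermediate
6 | 2,6-bis(benzyloxy)-3-bromo-4-methoxy-5-methylbenzaldehyde | O=Cc1c(OCc2ccccc2)c(C)c(OC)c(Br)c1OCc1ccccc1 | intermediate
7 | [2,6-bis(benzyloxy)-3-bromo-4-methoxy-5-methylphenyl]methanol | OCc1c(OCc2ccccc2)c(C)c(OC)c(Br)c1OCc1ccccc1 | intermediate
8 | 1,3-bis(benzyloxy)-4-bromo-2-(bromomethyl)-5-methoxy-6-methylbenzene | BrCc1c(OCc2ccccc2)c(C)c(OC)c(Br)c1OCc1ccccc1 | intermediate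
9 | tert-butyl vinyl ether | C=COC(C)(C)C | starting material
10 | 1,2-dibromo-1-tert-butoxyethane | BrCC(Br)OC(C)(C)C | intermediate
11 | (Z)-1-bromo-2-tert-butoxyethene | Br/C=C\OC(C)(C)C | intermediate
12 | sodium tert-butoxyacetylide | [Na+].[C-]#COC(C)(C)C | intermediate
13 | tert-butoxyacetylene | C#COC(C)(C)C | intermediate
14 | lithium tert-butoxyacetylide | [Li]C#COC(C)(C)C | intermediate
15 | 1,3-bis(benzyloxy)-4-bromo-2-(3-tert-butoxyprop-2-yn-1-yl)-5-methoxy-6-methylbenzene | CC(C)(C)OC#CCc1c(OCc2ccccc2)c(C)c(OC)c(Br)c1OCc1ccccc1 | intermediate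
16 | diethyl malonate | CCOC(=O)CC(=O)OCC | starting material
17 | sodium enolate of diethyl malonate | [Na+].CCOC(=O)[CH-]C(=O)OCC | intermediate
18 | diethyl 2-(Ar1-methyl)propanedioate | CCOC(=O)C(Cc1c(OCc2ccccc2)c(C)c(OC)c(Br)c1OCc1ccccc1)C(=O)OCC | intermediate
19 | 2-(Ar1-methyl)propanedioic acid | OC(=O)C(Cc1c(OCc2ccccc2)c(C)c(OC)c(Br)c1OCc1ccccc1)C(=O)O | intermediate
20 | 3-(Ar1)propanoic acid | OC(=O)CCc1c(OCc2ccccc2)c(C)c(OC)c(Br)c1OCc1ccccc1 | intermediate
21 | 3-(Ar1)propanoyl chloride | ClC(=O)CCc1c(OCc2ccccc2)c(C)c(OC)c(Br)c1OCc1ccccc1 | intermediate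
22 | 3-(Ar1)prop-1-en-1-one (arylmethylketene) | O=C=CCc1c(OCc2ccccc2)c(C)c(OC)c(Br)c1OCc1ccccc1 | intermediate
23 | 4-(Ar1-methyl)-3-tert-butoxycyclobut-2-en-1-one, racemic | O=C1C=C(OC(C)(C)C)C1Cc1c(OCc2ccccc2)c(C)c(OC)c(Br)c1OCc1ccccc1 | intermediate
24 | 5-(Ar1)-3-tert-butoxypenta-1,3-dien-1-one (vinylketene) | O=C=CC(OC(C)(C)C)=CCc1c(OCc2ccccc2)c(C)c(OC)c(Br)c1OCc1ccccc1 | intermediate
25 | 2-(Ar1-methyl)-3-tert-butoxy-4-[3-(Ar1)-1-tert-butoxyprop-1-en-1-yl]cyclobut-2-en-1-one | O=C1C(Cc2c(OCc3ccccc3)c(C)c(OC)c(Br)c2OCc2ccccc2)=C(OC(C)(C)C)C1C(OC(C)(C)C)=CCc1c(OCc2ccccc2)c(C)c(OC)c(Br)c1OCc1ccccc1 | intermediate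
26 | 7-(Ar1)-2-(Ar1-methyl)-3,5-di-tert-butoxyhepta-1,3,5-trien-1-one (dienylketene, 3Z) | O=C=C(Cc1c(OCc2ccccc2)c(C)c(OC)c(Br)c1OCc1ccccc1)C(OC(C)(C)C)=CC(OC(C)(C)C)=CCc1c(OCc2ccccc2)c(C)c(OC)c(Br)c1OCc1ccccc1 | intermediate
27 | 2,6-bis(Ar1-methyl)-3,5-di-tert-butoxycyclohexa-2,4-dien-1-one, racemic | O=C1C(Cc2c(OCc3ccccc3)c(C)c(OC)c(Br)c2OCc2ccccc2)=C(OC(C)(C)C)C=C(OC(C)(C)C)C1Cc1c(OCc2ccccc2)c(C)c(OC)c(Br)c1OCc1ccccc1 | intermediate
28 | 2,6-bis(Ar1-methyl)-3,5-di-tert-butoxyphenol | Oc1c(Cc2c(OCc3ccccc3)c(C)c(OC)c(Br)c2OCc2ccccc2)c(OC(C)(C)C)cc(OC(C)(C)C)c1Cc1c(OCc2ccccc2)c(C)c(OC)c(Br)c1OCc1ccccc1 | intermediate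
29 | trilithio derivative of 28 (lithium phenoxide, both ring A C1 lithiated) | [Li]Oc1c(Cc2c(OCc3ccccc3)c(C)c(OC)c([Li])c2OCc2ccccc2)c(OC(C)(C)C)cc(OC(C)(C)C)c1Cc1c(OCc2ccccc2)c(C)c(OC)c([Li])c1OCc1ccccc1 | intermediate
30 | 2,6-bis(Ar2-methyl)-3,5-di-tert-butoxyphenol | Oc1c(Cc2c(OCc3ccccc3)c(C)c(OC)c(C(=O)CCC)c2OCc2ccccc2)c(OC(C)(C)C)cc(OC(C)(C)C)c1Cc1c(OCc2ccccc2)c(C)c(OC)c(C(=O)CCC)c1OCc1ccccc1 | intermediate
31 | 2,4-bis(Ar2-methyl)benzene-1,3,5-triol | Oc1cc(O)c(Cc2c(OCc3ccccc3)c(C)c(OC)c(C(=O)CCC)c2OCc2ccccc2)c(O)c1Cc1c(OCc2ccccc2)c(C)c(OC)c(C(=O)CCC)c1OCc1ccccc1 | intermediate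
32 | (S)-2-methylbutanoic acid | CC[C@H](C)C(=O)O | starting material
33 | (S)-2-methylbutanoyl chloride | CC[C@H](C)C(=O)Cl | intermediate
34 | (2S)-1-[3,5-bis(Ar2-methyl)-2,4,6-trihydroxyphenyl]-2-methylbutan-1-one | CC[C@H](C)C(=O)c1c(O)c(Cc2c(OCc3ccccc3)c(C)c(OC)c(C(=O)CCC)c2OCc2ccccc2)c(O)c(Cc2c(OCc3ccccc3)c(C)c(OC)c(C(=O)CCC)c2OCc2ccccc2)c1O | intermediate
35 | agrimol B | CCCC(=O)c1c(O)c(Cc2c(O)c(Cc3c(O)c(C)c(OC)c(C(=O)CCC)c3O)c(O)c(C(=O)[C@@H](C)CC)c2O)c(O)c(C)c1OC | target

## Step count and least certain steps

Total step count: 19. Longest linear sequence: 15 steps (steps 1–6, 10–16, 18 and 19).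

Step 14 (key step). The most likely failure is inefficient photochemical ring opening because four electron-rich arenes compete for the light. Vinylketene 24 may also be lost by dimerisation, or the cascade may stall at vinylcyclobutenone 25. Heating cannot rescue the reaction, because the tert-butyl alkynyl ether fragments thermally. Fallback, from 8 and 23, back at 31:
- Coupling of 8 with HC≡CMgBr (CuBr cat., THF) would give the terminal alkyne 1,3-bis(benzyloxy)-4-bromo-5-methoxy-6-methyl-2-(prop-2-yn-1-yl)benzene F1.
- Deprotonation with LiN(SiMe3)2, oxidation of the acetylide with t-BuOOLi and O-silylation of the ynolate with i-Pr3SiOTf would give the silyl ynol ether {[3-(Ar1)prop-1-yn-1-yl]oxy}tri(propan-2-yl)silane F2, which does not fragment on heating.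
- F2 and 23 in toluene at 80–100 °C (thermal benzannulation) would give 2,6-bis(Ar1-methyl)-3-tert-butoxy-5-{[tri(propan-2-yl)silyl]oxy}phenol F3.
- The conditions of step 15 would give 2,6-bis(Ar2-methyl)-3-tert-butoxy-5-{[tri(propan-2-yl)silyl]oxy}phenol F4.
- Bu4NF in THF would give 2,4-bis(Ar2-methyl)-5-tert-butoxybenzene-1,3-diol F5, and the conditions of step 16 would then give 31.

Step 9. The hindered benzylic bromide may be C-alkylated too slowly, so that ionisation pathways or base-induced propargyl-to-allenyl isomerisation take over, and 15 may be hydrated during purification. Fallback, from 20, back at 15: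
- Esterification of 20 (Boc2O, DMAP, t-BuOH) would give tert-butyl 3-(Ar1)propanoate F6.
- Enolisation with LDA in THF–DMPU and O-phosphorylation with ClP(O)(OEt)2 would give the ketene acetal phosphate 3-(Ar1)-1-tert-butoxyprop-1-en-1-yl diethyl phosphate F7.
- A further two equivalents of LDA would eliminate the phosphate and give 15.

Step 13. The aldoketene 22 may dimerise or oligomerise faster than it adds to the alkyne, and 13 may be lost by thermal fragmentation. Fallback, from 15, back at 31:
- 15 and dichloroketene (Cl3CCOCl, Zn–Cu couple, Et2O) would give 2-(Ar1-methyl)-3-tert-butoxy-4,4-dichlorocyclobut-2-en-1-one F8.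
- Zn and NH4Cl in MeOH would give 2-(Ar1-methyl)-3-tert-butoxycyclobut-2-en-1-one F9.
- F9 and a second portion of 15 under the conditions of step 14 would give the regioisomeric phenol 2,4-bis(Ar1-methyl)-3,5-di-tert-butoxyphenol F10.
- The conditions of step 15 would give 2,4-bis(Ar2-methyl)-3,5-di-tert-butoxyphenol F11, and the conditions of step 16 would give 31, because both ether isomers lead to the same triol.

Step 15. The double exchange may be incomplete, or an aryllithium may be protonated through enolisation of the amide, leaving ring A C1–H; a benzyl ether next to the carbanion may also rearrange. Fallback, from 28, back at 30: the trilithio species would be trapped with butanal, a smaller and more electrophilic partner, to give 2,6-bis{[2,6-bis(benzyloxy)-3-(1-hydroxybutyl)-4-methoxy-5-methylphenyl]methyl}-3,5-di-tert-butoxyphenol F12 as a diastereomer mixture. Oxidation with Dess–Martin periodinane (NaHCO3, CH2Cl2) would give 30.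

Step 18. TiCl4 may cleave the benzyl ethers ortho to the ring A ketones, with C-benzylation of ring B C5, or the new ketone may enolise in its titanium chelate and erode the stereocentre. Fallback, from 31, back at 35: hydrogenolysis of 31 (H2, Pd/C, EtOAc) first would give 2,4-bis[(3-butanoyl-2,6-dihydroxy-4-methoxy-5-methylphenyl)methyl]benzene-1,3,5-triol F13, which has no benzyl ether. C-acylation of its only aromatic C–H with 33 and TiCl4 in CH2Cl2 at low temperature would give 35 directly.

## Further compounds

F1 | step 14 | 1,3-bis(benzyloxy)-4-bromo-5-methoxy-6-methyl-2-(prop-2-yn-1-yl)benzene | C#CCc1c(OCc2ccccc2)c(C)c(OC)c(Br)c1OCc1ccccc1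
F2 | step 14 | {[3-(Ar1)prop-1-yn-1-yl]oxy}tri(propan-2-yl)silane | CC(C)[Si](C(C)C)(C(C)C)OC#CCc1c(OCc2ccccc2)c(C)c(OC)c(Br)c1OCc1ccccc1
F3 | step 14 | 2,6-bis(Ar1-methyl)-3-tert-butoxy-5-{[tri(propan-2-yl)silyl]oxy}phenol | Oc1c(Cc2c(OCc3ccccc3)c(C)c(OC)c(Br)c2OCc2ccccc2)c(O[Si](C(C)C)(C(C)C)C(C)C)cc(OC(C)(C)C)c1Cc1c(OCc2ccccc2)c(C)c(OC)c(Br)c1OCc1ccccc1
F4 | step 14 | 2,6-bis(Ar2-methyl)-3-tert-butoxy-5-{[tri(propan-2-yl)silyl]oxy}phenol | Oc1c(Cc2c(OCc3ccccc3)c(C)c(OC)c(C(=O)CCC)c2OCc2ccccc2)c(O[Si](C(C)C)(C(C)C)C(C)C)cc(OC(C)(C)C)c1Cc1c(OCc2ccccc2)c(C)c(OC)c(C(=O)CCC)c1OCc1ccccc1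
F5 | step 14 | 2,4-bis(Ar2-methyl)-5-tert-butoxybenzene-1,3-diol | Oc1c(Cc2c(OCc3ccccc3)c(C)c(OC)c(C(=O)CCC)c2OCc2ccccc2)c(O)cc(OC(C)(C)C)c1Cc1c(OCc2ccccc2)c(C)c(OC)c(C(=O)CCC)c1OCc1ccccc1
F6 | step 9 | tert-butyl 3-(Ar1)propanoate | CC(C)(C)OC(=O)CCc1c(OCc2ccccc2)c(C)c(OC)c(Br)c1OCc1ccccc1
F7 | step 9 | 3-(Ar1)-1-tert-butoxyprop-1-en-1-yl diethyl phosphate | CCOP(=O)(OCC)OC(OC(C)(C)C)=CCc1c(OCc2ccccc2)c(C)c(OC)c(Br)c1OCc1ccccc1
F8 | step 13 | 2-(Ar1-methyl)-3-tert-butoxy-4,4-dichlorocyclobut-2-en-1-one | O=C1C(Cc2c(OCc3ccccc3)c(C)c(OC)c(Br)c2OCc2ccccc2)=C(OC(C)(C)C)C1(Cl)Cl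
F9 | step 13 | 2-(Ar1-methyl)-3-tert-butoxycyclobut-2-en-1-one | O=C1CC(OC(C)(C)C)=C1Cc1c(OCc2ccccc2)c(C)c(OC)c(Br)c1OCc1ccccc1
F10 | step 13 | 2,4-bis(Ar1-methyl)-3,5-di-tert-butoxyphenol | Oc1cc(OC(C)(C)C)c(Cc2c(OCc3ccccc3)c(C)c(OC)c(Br)c2OCc2ccccc2)c(OC(C)(C)C)c1Cc1c(OCc2ccccc2)c(C)c(OC)c(Br)c1OCc1ccccc1
F11 | step 13 | 2,4-bis(Ar2-methyl)-3,5-di-tert-butoxyphenol | Oc1cc(OC(C)(C)C)c(Cc2c(OCc3ccccc3)c(C)c(OC)c(C(=O)CCC)c2OCc2ccccc2)c(OC(C)(C)C)c1Cc1c(OCc2ccccc2)c(C)c(OC)c(C(=O)CCC)c1OCc1ccccc1
F12 | step 15 | 2,6-bis{[2,6-bis(benzyloxy)-3-(1-hydroxybutyl)-4-methoxy-5-methylphenyl]methyl}-3,5-di-tert-butoxyphenol (diastereomer mixture) | Oc1c(Cc2c(OCc3ccccc3)c(C)c(OC)c(C(O)CCC)c2OCc2ccccc2)c(OC(C)(C)C)cc(OC(C)(C)C)c1Cc1c(OCc2ccccc2)c(C)c(OC)c(C(O)CCC)c1OCc1ccccc1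
F13 | step 18 | 2,4-bis[(3-butanoyl-2,6-dihydroxy-4-methoxy-5-methylphenyl)methyl]benzene-1,3,5-triol | CCCC(=O)c1c(O)c(Cc2c(O)cc(O)c(Cc3c(O)c(C)c(OC)c(C(=O)CCC)c3O)c2O)c(O)c(C)c1OC
A1 | alternative 1 | trimer with both ring A butanoyl ketones, free ring A C2 hydroxyls and five butanoate esters (ring A C4 twice, ring B C2, C4, C6), ring B C5 unsubstituted | CCCC(=O)c1c(O)c(Cc2c(OC(=O)CCC)c(Cc3c(OC(=O)CCC)c(C)c(OC)c(C(=O)CCC)c3O)c(OC(=O)CCC)cc2OC(=O)CCC)c(OC(=O)CCC)c(C)c1OC
A2 | alternative 2 | trimer with both rings A complete and ring B as tribenzyl ether, ring B C5 unsubstituted | CCCC(=O)c1c(O)c(Cc2c(OCc4ccccc4)c(Cc3c(O)c(C)c(OC)c(C(=O)CCC)c3O)c(OCc4ccccc4)cc2OCc4ccccc4)c(O)c(C)c1OC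
A3 | alternative 2 | 1-methoxyhex-1-yn-3-one | CCCC(=O)C#COC
A4 | alternative 3 | dibenzyl 1,3-bis(Ar2-methyl)-2,4,6-trioxocyclohexane-1,3-dicarboxylate (diastereomer mixture) | O=C1CC(=O)C(Cc2c(OCc4ccccc4)c(C)c(OC)c(C(=O)CCC)c2OCc4ccccc4)(C(=O)OCc4ccccc4)C(=O)C1(Cc3c(OCc4ccccc4)c(C)c(OC)c(C(=O)CCC)c3OCc4ccccc4)C(=O)OCc4ccccc4
A5 | alternative 3 | malonyl dichloride | O=C(Cl)CC(=O)Cl
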